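It was impossible that the grey flask stood at equilibrium. At 120 h it held 64.6 mM of Q, the green flask with the same cQ and cG charged held 33.3 mM, and a catalyst cannot move an equilibrium. So I took J to be lost during the run, and I asked what one mM of J buys before it goes.

| flask | Q | G | J | time |
|---|---|---|---|---|
| grey | 100 mM | 110 mM | 2.00 mM |  |
| green | 100 mM | 110 mM | 4.00 mM |  |
| red | 100 mM | 55.0 mM | 2.00 mM |  |
| blue | 200 mM | 110 mM | 2.00 mM |  |
| ochre | 250 mM | 280 mM | 2.00 mM | 120 h |

| grey run: time / h | grey run: [Q] / mM | green run: time / h | green run: [Q] / mM | red run: time / h | red run: [Q] / mM | blue run: time / h | blue run: [Q] / mM |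
|---|---|---|---|---|---|---|---|
| 20 | 84.1 | 20 | 62.4 | 20 | 84.8 | 20 | 176.5 |
| 40 | 74.6 | 40 | 44.5 | 40 | 78.0 | 40 | 158.7 |
| 60 | 69.5 | 60 | 41.3 | 60 | 74.6 | 60 | 153.3 |
| 80 | 64.9 | 80 | 34.5 | 80 | 70.9 | 80 | 143.9 |
| 100 | 64.4 | 100 | 34.9 | 100 | 70.1 | 100 | 143.0 |
| 120 | 64.6 | 120 | 33.3 | 120 | 71.0 | 120 | 133.9 |

(standard deviation of a reading: 2 mM)

- Overall: Q + G -> E, with J as catalyst.
- Constant volume, constant temperature.
- What is held in complexes is read along with the free species.
- An order is taken over about fifteen percent of the charge, up and down.

- the power of [G] that the first rate follows, about the charge of the grey run; measure it at two percent of Q made into E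
- the power of [Q] that the first rate follows, about the charge of the grey run; measure it at two percent of Q made into E (one fixed amount of E, the same in the runs compared)
- Q in the ochre run at 120 h, as a share of the Q charged

My guess was that the Q turned per J lost grows in proportion to cQ. Then Q falls by a fixed share per J lost, and the curve can be replaced by one number for its end: L, the logarithm of cQ charged over cQ at 120 h. Grey gave L = 0.437.

I then turned the settings one at a time. The blue flask has twice the cQ of grey, and by hand L should stay put. Blue gave 0.401, a reading with its scatter.

The red flask has half the cG of grey. If cG did not count, L should again stay put, but red gave 0.342, lower than grey. So cG counts when it is cut against cQ. The ochre flask, though, keeps nearly grey's ratio of cG to cQ, 1.12 against 1.10.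

The green flask has twice the cJ of grey, and by hand L should follow it. Green gave 1.10, a ratio of 2.52 to grey. A straight line through these two flasks gives the spend, the rise of L per mM of J charged, as 0.331 mM⁻¹. It meets L = 0 at a dead charge of 0.681 mM, read as a stoichiometric poison would be.

The ochre flask has grey's cJ, so I reckoned its L equal to grey's, which leaves 64.6% of its Q.

The forecast said 68%, within 62% to 73%, above my figure. It gave orders of 0.25 in G and 0.7 in Q; for G its ground was “Halving G barely changes the early rate”.

The flask gave 65.0% of Q, with orders 0.47 in G and 0.54 in Q.

    J + Q → JQ (21.17 M⁻¹ h⁻¹)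
    JQ + G → Gy (20.52 M⁻¹ h⁻¹)
    Gy → E + J (16.38 h⁻¹)
    J + Qe → Ze
    J → Ze (0.05832 h⁻¹)

The loss of J to Ze is what stopped the ochre flask: with that step removed, it held 20.5% of its Q instead of 65.0% at 120 h. Its L was 0.431, and the spend on the J above the dead charge gives 0.437. With the step J + Qe → Ze taken away, the full 2.00 mM of J counts, so the spend gives 51.6% of Q, and the ochre flask run that way held 49.6%.

The earlier runs and the new flask were computed with made-up constants.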